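**Retrosynthetic overview**

- The target is an upper 7,4'-dihydroxyflavan-3-ol unit (rings A, B, C; 2S,3R,4R, all-trans) joined C4→C8 to (−)-epicatechin (rings D, E, F; 2R,3R). The last disconnection is six benzyl ethers (global hydrogenolysis).
- Interflavan C4–C8 bond: Friedel–Crafts attack of C8 of tetra-O-benzylepicatechin on a C4 cation released from a 3,4-cis cyclic phenylboronate; the boron-tethered leaving oxygen blocks the face of O3, so the new bond is 3,4-trans.
- Key disconnection: ring C (C4–C4a and O1–C2 bonds) and the 1,3,2-dioxaborolane are closed in one operation from 3-(benzyloxy)phenol, a (2S,3R)-epoxy aldehyde and PhB(OH)2.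
- The epoxy aldehyde comes from 4-(benzyloxy)benzaldehyde by Wittig homologation and organocatalytic asymmetric epoxidation, the only source of absolute configuration for the upper unit.
- Ring order: rings A, B, D, E and F are bought intact; oxirane (step 2), then ring C together with the dioxaborolane (step 3), then the dioxaborolane is opened in the coupling (step 5).

Assumption: (−)-epicatechin, which already carries the (2R,3R) lower unit, is taken as an acceptable inexpensive commercial starting material.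

**Route**

Step 1
Reactants: 1 4-(benzyloxy)benzaldehyde; 2 (triphenylphosphoranylidene)acetaldehyde
Product: 3 (2E)-3-[4-(benzyloxy)phenyl]prop-2-enal
Conditions: 2 (1.15 equiv), toluene, 80 °C, 16 h
Reagents that add atoms: none
Why: Wittig olefination with the stabilised formyl ylide gives the (E)-enal selectively, and no stereocentre is formed.

Step 2
Reactants: 3 (2E)-3-[4-(benzyloxy)phenyl]prop-2-enal
Product: 4 (2S,3R)-3-[4-(benzyloxy)phenyl]oxirane-2-carbaldehyde
Conditions: 35% aq H2O2 (1.3 equiv), (S)-2-{bis[3,5-bis(trifluoromethyl)phenyl][(trimethylsilyl)oxy]methyl}pyrrolidine (10 mol%), CH2Cl2, 23 °C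
Reagents that add atoms: hydrogen peroxide, OO
Why: Jørgensen-type organocatalytic epoxidation (iminium conjugate addition of H2O2, then enamine 3-exo closure), in which the peroxide should enter anti to the diaryl(silyloxy)methyl group of the (S)-catalyst, setting C3 as R and, after closure on the same face, C2 as S in the trans-oxirane; the absolute sense is assigned from the steric model of this catalyst class, not from a recalled literature value, and is confirmed by reducing an aliquot to the known epoxy alcohol (the enantiomeric catalyst would give ent-4).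

Step 3
Reactants: 4 (2S,3R)-3-[4-(benzyloxy)phenyl]oxirane-2-carbaldehyde; 5 3-(benzyloxy)phenol
Product: 7 (2S,3R,4R)-7-(benzyloxy)-2-[4-(benzyloxy)phenyl]chromane-3,4-diyl phenylboronate, via benzodioxaborin oxirane 6 (not isolated)
Conditions: PhB(OH)2 (1.05 equiv), 4 Å molecular sieves, toluene, 23 °C; then EtCO2H (10 mol%), 50 °C
Reagents that add atoms: phenylboronic acid, OB(O)c1ccccc1
Why: Proposed new method: phenylboronic acid tethers phenol 5 to aldehyde 4 so that C–C bond formation occurs ortho to the hydroxyl and para to the benzyloxy group (Nagata-type ortho-hydroxyalkylation giving 6, with Cornforth/Felkin addition anti to the oxirane oxygen setting the carbinol carbon as R), then the labile aryl–O–B bond is exchanged by the acid and the freed phenol opens the boron-activated oxirane 6-endo at the 4-benzyloxybenzylic carbon with inversion (C2 becomes S, C3 stays R, 2,3-trans) while boron closes on the resulting 3,4-cis-diol, so ring C and the dioxaborolane form in the same flask; the closest known reactions are the phenylboronic acid-mediated ortho-hydroxyalkylation of phenols with aldehydes and the acid-promoted 6-endo cyclisation of 2-(2-hydroxybenzyl)-3-aryloxiranes to 2,3-trans-flavan-3-ols.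

Step 4
Reactants: 8 (−)-epicatechin
Product: 9 (2R,3R)-5,7-bis(benzyloxy)-2-[3,4-bis(benzyloxy)phenyl]chroman-3-ol
Conditions: BnBr (4.4 equiv), K2CO3 (5 equiv), DMF, 0 → 23 °C, argon
Reagents that add atoms: benzyl bromide, BrCc1ccccc1
Why: Williamson etherification of the four phenols, which K2CO3 deprotonates while the aliphatic 3-OH stays free, under mild oxygen-free conditions that leave C2 and C3 unchanged.

Step 5
Reactants: 7 (2S,3R,4R)-7-(benzyloxy)-2-[4-(benzyloxy)phenyl]chromane-3,4-diyl phenylboronate; 9 (2R,3R)-5,7-bis(benzyloxy)-2-[3,4-bis(benzyloxy)phenyl]chroman-3-ol (3 equiv)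
Product: 11 (2S,3R,4R)-7-(benzyloxy)-2-[4-(benzyloxy)phenyl]-4-{(2R,3R)-5,7-bis(benzyloxy)-2-[3,4-bis(benzyloxy)phenyl]-3-hydroxychroman-8-yl}chroman-3-ol, via boronic half-ester 10 (not isolated)
Conditions: Me3SiOTf (0.3 equiv), CH2Cl2, −40 → 0 °C; then aq NaHCO3
Reagents that add atoms: none
Why: Proposed new method: Me3SiOTf ionises the benzylic C4–O bond of the cyclic boronate (cation stabilised by O1 and the para 7-benzyloxy group) while the departing oxygen stays tied through boron to O3 on that face, so C8 of 9 (less hindered than C6, which sits between two benzyloxy groups) attacks from the opposite face in a Friedel–Crafts alkylation and sets C4 as R (3,4-trans) without touching C2 or C3, and aqueous work-up hydrolyses half-ester 10; the closest known reactions are the Lewis acid-catalysed coupling of 4-O-alkyl flavan-3-ols with benzylated flavan-3-ols and the Lewis acid-mediated substitution of benzylic boronates (benzodioxaborins).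

Step 6
Reactants: 11 (2S,3R,4R)-7-(benzyloxy)-2-[4-(benzyloxy)phenyl]-4-{(2R,3R)-5,7-bis(benzyloxy)-2-[3,4-bis(benzyloxy)phenyl]-3-hydroxychroman-8-yl}chroman-3-ol
Product: 12 (2R,3R)-2-(3,4-dihydroxyphenyl)-8-[(2S,3R,4R)-3,7-dihydroxy-2-(4-hydroxyphenyl)chroman-4-yl]chromane-3,5,7-triol
Conditions: H2 (1 atm), Pd(OH)2/C, THF/MeOH/H2O (20:1:1), 23 °C
Reagents that add atoms: none
Why: Hydrogenolysis of the six benzyl ethers over Pd(OH)2/C is the standard final step for benzylated proanthocyanidins and leaves the ring ethers, the interflavan C–C bond and all five stereocentres unchanged.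

**Compound list**

1 | 4-(benzyloxy)benzaldehyde | O=Cc1ccc(OCc2ccccc2)cc1 | starting material
2 | (triphenylphosphoranylidene)acetaldehyde | O=CC=P(c1ccccc1)(c1ccccc1)c1ccccc1 | starting material
3 | (2E)-3-[4-(benzyloxy)phenyl]prop-2-enal | O=C/C=C/c1ccc(OCc2ccccc2)cc1 | intermediate
4 | (2S,3R)-3-[4-(benzyloxy)phenyl]oxirane-2-carbaldehyde (trans) | O=C[C@H]1O[C@@H]1c1ccc(OCc2ccccc2)cc1 | intermediate
5 | 3-(benzyloxy)phenol | Oc1cccc(OCc2ccccc2)c1 | starting material
6 | (4R)-7-(benzyloxy)-4-{(2R,3R)-3-[4-(benzyloxy)phenyl]oxiran-2-yl}-2-phenyl-4H-1,3,2-benzodioxaborinine | c1ccccc1B2Oc3cc(OCc4ccccc4)ccc3[C@@H](O2)[C@H]5O[C@@H]5c6ccc(OCc7ccccc7)cc6 | intermediate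
7 | (2S,3R,4R)-7-(benzyloxy)-2-[4-(benzyloxy)phenyl]chromane-3,4-diyl phenylboronate (cyclic ester of the 2,3-trans-3,4-cis diol) | c5ccccc5COc1ccc([C@@H]2Oc3cc(OCc5ccccc5)ccc3[C@H]4OB(c5ccccc5)O[C@@H]24)cc1 | intermediate
8 | (−)-epicatechin, (2R,3R)-2-(3,4-dihydroxyphenyl)chromane-3,5,7-triol | c1c(O)cc(O)c2c1O[C@H](c1ccc(O)c(O)c1)[C@H](O)C2 | starting material
9 | (2R,3R)-5,7-bis(benzyloxy)-2-[3,4-bis(benzyloxy)phenyl]chroman-3-ol (tetra-O-benzyl-(−)-epicatechin) | c1c(OCc3ccccc3)cc(OCc3ccccc3)c2c1O[C@H](c1ccc(OCc3ccccc3)c(OCc3ccccc3)c1)[C@H](O)C2 | intermediate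
10 | {[(2S,3R,4R)-7-(benzyloxy)-2-[4-(benzyloxy)phenyl]-4-{(2R,3R)-5,7-bis(benzyloxy)-2-[3,4-bis(benzyloxy)phenyl]-3-hydroxychroman-8-yl}chroman-3-yl]oxy}(phenyl)borinic acid (mono-ester of phenylboronic acid at the upper 3-OH) | c5ccccc5COc1ccc([C@@H]2Oc3cc(OCc5ccccc5)ccc3[C@H](c3c(OCc5ccccc5)cc(OCc5ccccc5)c4c3O[C@H](c3ccc(OCc5ccccc5)c(OCc5ccccc5)c3)[C@H](O)C4)[C@H]2OB(O)c5ccccc5)cc1 | intermediate
11 | (2S,3R,4R)-7-(benzyloxy)-2-[4-(benzyloxy)phenyl]-4-{(2R,3R)-5,7-bis(benzyloxy)-2-[3,4-bis(benzyloxy)phenyl]-3-hydroxychroman-8-yl}chroman-3-ol | c5ccccc5COc1ccc([C@@H]2Oc3cc(OCc5ccccc5)ccc3[C@H](c3c(OCc5ccccc5)cc(OCc5ccccc5)c4c3O[C@H](c3ccc(OCc5ccccc5)c(OCc5ccccc5)c3)[C@H](O)C4)[C@H]2O)cc1 | intermediate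
12 | (2R,3R)-2-(3,4-dihydroxyphenyl)-8-[(2S,3R,4R)-3,7-dihydroxy-2-(4-hydroxyphenyl)chroman-4-yl]chromane-3,5,7-triol | Oc1ccc([C@@H]2Oc3cc(O)ccc3[C@H](c3c(O)cc(O)c4c3O[C@H](c3ccc(O)c(O)c3)[C@H](O)C4)[C@H]2O)cc1 | target

**Step count and risks**

Total steps: 6. Longest linear sequence: 5 (steps 1, 2, 3, 5, 6; step 4 is a side branch).

Steps most likely to fail:

1. Step 3 (boron-relay annulation). The electron-rich oxirane may open or rearrange before C–C bond formation, the relay may stop at 6, or a boron-bridged syn delivery may erode the 2,3-trans selectivity. The fallback sets out from 4 and 5 and comes back at 11. The halide-free magnesium bis(aryloxide) made from 5 and Mg(OMe)2 in toluene is added to 4 (metal-phenoxide-directed ortho-hydroxyalkylation, chelation controlled) to give 5-(benzyloxy)-2-{(S)-[(2R,3R)-3-[4-(benzyloxy)phenyl]oxiran-2-yl](hydroxy)methyl}phenol F1. Pyridinium p-toluenesulfonate in CH2Cl2 then closes ring C by 6-endo oxirane opening to (2S,3R,4S)-7-(benzyloxy)-2-[4-(benzyloxy)phenyl]chromane-3,4-diol F2. This free diol is coupled with 9 (Me3SiOTf, CH2Cl2, −40 °C) to give 11 without boron; either C4 epimer of F2 ionises to the same cation.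

2. Step 5 (interflavan coupling). The boronate may ionise sluggishly, and C6 attack, the 3,4-cis epimer or over-alkylation may compete.

3. Step 2 (organocatalytic epoxidation). The electron-rich enal may react slowly, and the 4-alkoxyphenyl oxirane is acid-sensitive. The fallback sets out from 3 and comes back at 4. NaBH4/CeCl3·7H2O reduces 3 to (2E)-3-[4-(benzyloxy)phenyl]prop-2-en-1-ol F3. Sharpless asymmetric epoxidation (Ti(OiPr)4, D-(−)-diisopropyl tartrate, t-BuOOH, 4 Å molecular sieves, CH2Cl2, −20 °C) gives [(2R,3R)-3-[4-(benzyloxy)phenyl]oxiran-2-yl]methanol F4. Parikh–Doering oxidation (SO3·pyridine, DMSO, Et3N, 0 °C) returns 4.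

**Further compounds**

F1 | step 3 | 5-(benzyloxy)-2-{(S)-[(2R,3R)-3-[4-(benzyloxy)phenyl]oxiran-2-yl](hydroxy)methyl}phenol | Oc1cc(OCc2ccccc2)ccc1[C@H](O)[C@H]1O[C@@H]1c1ccc(OCc2ccccc2)cc1
F2 | step 3 | (2S,3R,4S)-7-(benzyloxy)-2-[4-(benzyloxy)phenyl]chromane-3,4-diol | c5ccccc5COc1ccc([C@@H]2Oc3cc(OCc5ccccc5)ccc3[C@H](O)[C@H]2O)cc1
F3 | step 2 | (2E)-3-[4-(benzyloxy)phenyl]prop-2-en-1-ol | OC/C=C/c1ccc(OCc2ccccc2)cc1
F4 | step 2 | [(2R,3R)-3-[4-(benzyloxy)phenyl]oxiran-2-yl]methanol | OC[C@H]1O[C@@H]1c1ccc(OCc2ccccc2)cc1
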